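The methylene-lactone ring (O–C8–C7–C11–C12, germacrane numbering) is disconnected at C7–C11 and O–C8. The precursor is an acyclic (E)-C7=C8 alkene carrying the finished furanone, the bought C6 carbinol (as PMB ether) and, on a temporary C5 hydroxyl, a malonic half-ester. Mn(OAc)3 oxidation makes the C11 radical close 6-exo on C7 and lactonises the resulting C8 radical, so C6 sets C7 and C8 in one event; the step exploits the contiguous C6(O)–C7–C8(O) triad around that ring. The tether carbonyl then leaves as CO2 during Mannich methylenation, freeing C5 for vinylation and ring-closing metathesis (C4=C5) of the ten-membered ring.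

Key step: step 8

Remark on numbering: C1 is the furanone ketone, C2=C3 the furanone alkene, C4=C5 the ring alkene, C6 the ester carbinol, C7 and C8 the lactone ring carbons (C8 bears the lactone oxygen), C9 the methylene, C10 the quaternary carbon, C11–C13 the methylene-lactone carbons, C14 and C15 the methyls. Intermediates keep these labels. PMB = 4-methoxybenzyl.

Assumption: (2R)-but-3-ene-1,2-diol, 2-methylbut-1-en-3-yne and (2Z)-2-methylbut-2-en-1-ol are taken as purchasable.

Step 1
Reactants: 1 (S)-lactic acid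
Product: 2 (2S,5S)-2-tert-butyl-5-methyl-1,3-dioxolan-4-one
Conditions: pivalaldehyde, p-TsOH·H2O (cat.), H2SO4 (cat.), pentane, reflux with water separator; crystallisation of the cis isomer
Reagents that add atoms: pivalaldehyde, CC(C)(C)C=O
Why: Acid-catalysed acetalisation for self-regeneration of the stereocentre; the acetal carbon is set under thermodynamic control (cis) and the isomer is purified by crystallisation.

Step 2
Reactants: 2 (cis-dioxolanone)
Product: 3 (2S,5R)-2-tert-butyl-5-methyl-5-(prop-2-en-1-yl)-1,3-dioxolan-4-one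
Conditions: LiN(i-Pr)2, THF, −78 °C; allyl bromide, −78 → −30 °C
Reagents that add atoms: allyl bromide, C=CCBr
Why: Enolate alkylation of the dioxolanone; the electrophile should enter trans to the tert-butyl group, so the acetal carbon sets the quaternary C10 centre.

Step 3
Reactants: 3 (allylated dioxolanone); 4 2-methylbut-1-en-3-yne
Product: 6 (2R)-2-methyl-2-(prop-2-en-1-yl)-5-(prop-1-en-2-yl)furan-3(2H)-one, via hydroxy ynone 5 (not isolated)
Conditions: 4, n-BuLi, THF, −78 °C; then 3, −78 → −20 °C; then MeOH, K2CO3 (cat.), rt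
Reagents that add atoms: none
Why: Addition of the lithium acetylide to the lactone-type carbonyl (collapse releases pivalaldehyde) should give the γ-hydroxy ynone, which closes by base-mediated 5-endo-dig oxa-Michael addition to the 3(2H)-furanone; C10 is not touched.

Step 4
Reactants: 7 (2R)-but-3-ene-1,2-diol
Product: 8 (4R)-4-ethenyl-2-(4-methoxyphenyl)-1,3-dioxolane (both configurations at the acetal carbon)
Conditions: 4-methoxybenzaldehyde dimethyl acetal, PPTS (cat.), CH2Cl2, rt
Reagents that add atoms: 4-methoxybenzaldehyde dimethyl acetal, COC(OC)c1ccc(OC)cc1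
Why: Acid-catalysed transacetalisation of the 1,2-diol; C6 is untouched and the acetal-carbon mixture is of no consequence.

Step 5
Reactants: 8 (PMP acetal)
Product: 9 (2R)-2-[(4-methoxybenzyl)oxy]but-3-en-1-ol
Conditions: i-Bu2AlH, CH2Cl2, −78 → 0 °C; aqueous Rochelle salt
Reagents that add atoms: none
Why: Regioselective reductive acetal opening; the aluminium hydride coordinates the less hindered primary oxygen, so the PMB group should end on the secondary (C6) oxygen.

Step 6
Reactants: 6 (allyl furanone); 9 (PMB ether alcohol, excess)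
Product: 10 (2R)-2-{(2E,4R)-5-hydroxy-4-[(4-methoxybenzyl)oxy]pent-2-en-1-yl}-2-methyl-5-(prop-1-en-2-yl)furan-3(2H)-one
Conditions: second-generation Hoveyda–Grubbs catalyst (5 mol %), CH2Cl2, 40 °C
Reagents that add atoms: none
Why: Olefin cross-metathesis of the two monosubstituted alkenes; the (E)-C7=C8 alkene is favoured thermodynamically and the conjugated 1,1-disubstituted isopropenyl group should stay inert.

Step 7
Reactants: 10 (primary alcohol)
Product: 11 3-({(2R,3E)-2-[(4-methoxybenzyl)oxy]-5-[(2R)-2-methyl-3-oxo-5-(prop-1-en-2-yl)-2,3-dihydrofuran-2-yl]pent-3-en-1-yl}oxy)-3-oxopropanoic acid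
Conditions: Meldrum's acid, toluene, 95 °C
Reagents that add atoms: Meldrum's acid, CC1(C)OC(=O)CC(=O)O1
Why: Thermal acylation by Meldrum's acid (through the acylketene) should give the malonic half-ester of the primary alcohol directly, with loss of acetone.

Step 8
Reactants: 11 (malonic half-ester)
Product: 12 (1S,3aR,7R,7aR)-7-[(4-methoxybenzyl)oxy]-1-{[(2R)-2-methyl-3-oxo-5-(prop-1-en-2-yl)-2,3-dihydrofuran-2-yl]methyl}tetrahydro-1H-furo[3,4-c]pyran-3,4-dione
Conditions: Mn(OAc)3·2H2O (2.2 equiv), NaOAc, degassed AcOH (0.02 M), 40 °C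
Reagents that add atoms: none
Why: Mn(OAc)3 should oxidise the manganese-bound malonic half-ester to the electrophilic C11 radical, which adds 6-exo-trig to C7 of the (E)-C7=C8 alkene; the secondary C8 radical is then oxidised within the manganese carboxylate and captured by the C12 carboxylate oxygen, so C11–C7 and O–C8 form in one operation. The closest known reaction type is the Mn(OAc)3-mediated oxidative radical cyclisation–lactonisation of unsaturated malonates. The temporary δ-lactone closes by 6-exo-trig radical addition through the ester tether, and the γ-lactone by 5-exo capture of the oxidised C8 centre by oxygen. C7 is controlled by the allylic C6 stereocentre (chair-like transition state with C6–OPMB pseudo-equatorial and C6–H eclipsing the alkene, placing O6 and C8 trans on the six-membered ring), C8 by closure with C9 anti to C6 on the γ-lactone, and C11 (destroyed in step 9, so of no consequence) by the ring fusion. The step needs 6-exo over 7-endo attack and chemoselectivity for the isolated alkene over the cross-conjugated dienone and the arene; tether length, the electrophilic radical and the mild temperature are expected to secure this.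

Step 9
Reactants: 12 (bislactone)
Product: 15 (4R,5S)-4-{(1R)-2-hydroxy-1-[(4-methoxybenzyl)oxy]ethyl}-3-methylidene-5-{[(2R)-2-methyl-3-oxo-5-(prop-1-en-2-yl)-2,3-dihydrofuran-2-yl]methyl}oxolan-2-one, via Mannich base 13 (not isolated), via amino acid 14 (not isolated)
Conditions: Eschenmoser's salt, MeCN, 0 °C → rt; then LiOH, THF–H2O, 0 °C; then AcOH to pH 5, 50 °C
Reagents that add atoms: Eschenmoser's salt, C[N+](C)=C.[I-]
Why: Mannich aminomethylation of the acidic C11–H, hydrolytic opening of the more reactive δ-lactone and decarboxylative elimination of dimethylamine (decarboxylative Mannich methylenation) should excise the tether carbonyl as CO2, create C11=C13 and release the C5 hydroxyl; no stereocentre of the target is involved.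

Step 10
Reactants: 15 (primary alcohol)
Product: 16 (2R)-2-[(4-methoxybenzyl)oxy]-2-[(2S,3R)-4-methylidene-2-{[(2R)-2-methyl-3-oxo-5-(prop-1-en-2-yl)-2,3-dihydrofuran-2-yl]methyl}-5-oxooxolan-3-yl]acetaldehyde
Conditions: Dess–Martin periodinane, NaHCO3, CH2Cl2, 0 °C → rt
Reagents that add atoms: none
Why: Dess–Martin oxidation under buffered, non-basic conditions should keep the α-alkoxy aldehyde (C6) configurationally intact.

Step 11
Reactants: 16 (aldehyde)
Product: 17 (4R,5S)-4-{(1S)-1-[(4-methoxybenzyl)oxy]prop-2-en-1-yl}-3-methylidene-5-{[(2R)-2-methyl-3-oxo-5-(prop-1-en-2-yl)-2,3-dihydrofuran-2-yl]methyl}oxolan-2-one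
Conditions: Zn, CH2Br2, TiCl4 (Lombardo reagent), THF–CH2Cl2, 0 °C → rt
Reagents that add atoms: dibromomethane, BrCBr
Why: Takai–Lombardo methylenation with a non-basic titanium methylidene is chemoselective for the aldehyde over lactone and enone carbonyls and should not epimerise C6 or add to the methylene lactone.

Step 12
Reactants: 17 (diene)
Product: 18 6-O-(4-methoxybenzyl)-(4Z)-6-hydroxy-1-oxo-3,10-epoxygermacra-2,4,11(13)-trien-12,8-olide, configured at C6, C7, C8 and C10 as in 23
Conditions: second-generation Hoveyda–Grubbs catalyst (15 mol %), toluene (1 mM), 100 °C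
Reagents that add atoms: none
Why: Ring-closing metathesis from the C6 vinyl group onto the furanone isopropenyl group should form the trisubstituted C4=C5 alkene, whose Z geometry is enforced by the furanone-bridged ten-membered ring.

Step 13
Reactants: 18 (PMB ether)
Product: 19 (4Z)-6-hydroxy-1-oxo-3,10-epoxygermacra-2,4,11(13)-trien-12,8-olide, configured as in 23
Conditions: DDQ, CH2Cl2–pH 7 buffer, 0 °C → rt
Reagents that add atoms: none
Why: Oxidative cleavage of the PMB ether through the benzylic oxocarbenium ion; no stereocentre is affected.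

Step 14
Reactants: 20 (2Z)-2-methylbut-2-en-1-ol
Product: 21 [(2S,3R)-2,3-dimethyloxiran-2-yl]methanol
Conditions: Ti(OiPr)4 (10 mol %), L-(+)-diethyl tartrate (12 mol %), t-BuOOH, 4 Å molecular sieves, CH2Cl2, −20 °C
Reagents that add atoms: tert-butyl hydroperoxide, CC(C)(C)OO
Why: Sharpless asymmetric epoxidation; the L-(+)-tartrate catalyst should deliver oxygen to the alkene face that gives the (2S,3R)-epoxy alcohol (reagent control).

Step 15
Reactants: 21 (epoxy alcohol)
Product: 22 (2R,3R)-2,3-dimethyloxirane-2-carboxylic acid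
Conditions: RuCl3·xH2O (2 mol %), NaIO4, CCl4–MeCN–H2O, rt
Reagents that add atoms: water, O
Why: Ruthenium tetroxide oxidation of the primary alcohol to the acid through the aldehyde hydrate; the epoxide is not touched.

Step 16
Reactants: 19 (macrocyclic alcohol); 22 (epoxy acid)
Product: 23 target CNP0258430.3
Conditions: 22, 2,4,6-trichlorobenzoyl chloride, Et3N, THF, rt; then 19, DMAP, toluene, rt
Reagents that add atoms: none
Why: Yamaguchi esterification through the mixed anhydride; acylation takes place at oxygen, so C6 is retained.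

Compound list
1 | (S)-lactic acid, (2S)-2-hydroxypropanoic acid | C[C@H](O)C(=O)O | starting material
2 | (2S,5S)-2-tert-butyl-5-methyl-1,3-dioxolan-4-one | C[C@@H]1O[C@H](C(C)(C)C)OC1=O | intermediate
3 | (2S,5R)-2-tert-butyl-5-methyl-5-(prop-2-en-1-yl)-1,3-dioxolan-4-one | C=CC[C@@]1(C)O[C@H](C(C)(C)C)OC1=O | intermediate
4 | 2-methylbut-1-en-3-yne | C=C(C)C#C | starting material
5 | (6R)-6-hydroxy-2,6-dimethylnona-1,8-dien-3-yn-5-one | C=CC[C@@](C)(O)C(=O)C#CC(C)=C | intermediate
6 | (2R)-2-methyl-2-(prop-2-en-1-yl)-5-(prop-1-en-2-yl)furan-3(2H)-one | C=CC[C@@]1(C)OC(=CC1=O)C(C)=C | intermediate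
7 | (2R)-but-3-ene-1,2-diol | OC[C@H](O)C=C | starting material
8 | (4R)-4-ethenyl-2-(4-methoxyphenyl)-1,3-dioxolane (both configurations at the acetal carbon) | C=C[C@@H]1COC(c2ccc(OC)cc2)O1 | intermediate
9 | (2R)-2-[(4-methoxybenzyl)oxy]but-3-en-1-ol | OC[C@H](OCc1ccc(OC)cc1)C=C | intermediate
10 | (2R)-2-{(2E,4R)-5-hydroxy-4-[(4-methoxybenzyl)oxy]pent-2-en-1-yl}-2-methyl-5-(prop-1-en-2-yl)furan-3(2H)-one | OC[C@H](OCc1ccc(OC)cc1)/C=C/C[C@@]1(C)OC(=CC1=O)C(C)=C | intermediate
11 | 3-({(2R,3E)-2-[(4-methoxybenzyl)oxy]-5-[(2R)-2-methyl-3-oxo-5-(prop-1-en-2-yl)-2,3-dihydrofuran-2-yl]pent-3-en-1-yl}oxy)-3-oxopropanoic acid | OC(=O)CC(=O)OC[C@H](OCc1ccc(OC)cc1)/C=C/C[C@@]1(C)OC(=CC1=O)C(C)=C | intermediate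
12 | (1S,3aR,7R,7aR)-7-[(4-methoxybenzyl)oxy]-1-{[(2R)-2-methyl-3-oxo-5-(prop-1-en-2-yl)-2,3-dihydrofuran-2-yl]methyl}tetrahydro-1H-furo[3,4-c]pyran-3,4-dione (γ-lactone fused to the temporary δ-lactone) | O=C1OC[C@H](OCc2ccc(OC)cc2)[C@H]3[C@H](C[C@@]4(C)OC(=CC4=O)C(C)=C)OC(=O)[C@@H]13 | intermediate
13 | (1S,3aS,7R,7aR)-3a-[(dimethylamino)methyl] derivative of 12 | O=C1OC[C@H](OCc2ccc(OC)cc2)[C@H]3[C@H](C[C@@]4(C)OC(=CC4=O)C(C)=C)OC(=O)[C@@]13CN(C)C | intermediate
14 | (3S,4R,5S)-3-[(dimethylamino)methyl]-4-{(1R)-2-hydroxy-1-[(4-methoxybenzyl)oxy]ethyl}-5-{[(2R)-2-methyl-3-oxo-5-(prop-1-en-2-yl)-2,3-dihydrofuran-2-yl]methyl}-2-oxooxolane-3-carboxylic acid | OC[C@H](OCc1ccc(OC)cc1)[C@H]2[C@H](C[C@@]3(C)OC(=CC3=O)C(C)=C)OC(=O)[C@@]2(CN(C)C)C(O)=O | intermediate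
15 | (4R,5S)-4-{(1R)-2-hydroxy-1-[(4-methoxybenzyl)oxy]ethyl}-3-methylidene-5-{[(2R)-2-methyl-3-oxo-5-(prop-1-en-2-yl)-2,3-dihydrofuran-2-yl]methyl}oxolan-2-one | C=C1C(=O)O[C@@H](C[C@@]2(C)OC(=CC2=O)C(C)=C)[C@@H]1[C@H](CO)OCc1ccc(OC)cc1 | intermediate
16 | (2R)-2-[(4-methoxybenzyl)oxy]-2-[(2S,3R)-4-methylidene-2-{[(2R)-2-methyl-3-oxo-5-(prop-1-en-2-yl)-2,3-dihydrofuran-2-yl]methyl}-5-oxooxolan-3-yl]acetaldehyde | C=C1C(=O)O[C@@H](C[C@@]2(C)OC(=CC2=O)C(C)=C)[C@@H]1[C@H](C=O)OCc1ccc(OC)cc1 | intermediate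
17 | (4R,5S)-4-{(1S)-1-[(4-methoxybenzyl)oxy]prop-2-en-1-yl}-3-methylidene-5-{[(2R)-2-methyl-3-oxo-5-(prop-1-en-2-yl)-2,3-dihydrofuran-2-yl]methyl}oxolan-2-one | C=C1C(=O)O[C@@H](C[C@@]2(C)OC(=CC2=O)C(C)=C)[C@@H]1[C@H](C=C)OCc1ccc(OC)cc1 | intermediate
18 | 6-O-(4-methoxybenzyl)-(4Z)-6-hydroxy-1-oxo-3,10-epoxygermacra-2,4,11(13)-trien-12,8-olide, configured at C6, C7, C8 and C10 as in 23 | C=C1C(=O)O[C@H]2C[C@@]3(C)OC(=CC3=O)/C(C)=C\[C@H](OCc4ccc(OC)cc4)[C@H]12 | intermediate
19 | (4Z)-6-hydroxy-1-oxo-3,10-epoxygermacra-2,4,11(13)-trien-12,8-olide, same spatial configuration as 23 | C=C1C(=O)O[C@H]2C[C@@]3(C)OC(=CC3=O)/C(C)=C\[C@H](O)[C@H]12 | intermediate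
20 | (2Z)-2-methylbut-2-en-1-ol | C/C=C(/C)CO | starting material
21 | [(2S,3R)-2,3-dimethyloxiran-2-yl]methanol | OC[C@]1(C)O[C@@H]1C | intermediate
22 | (2R,3R)-2,3-dimethyloxirane-2-carboxylic acid | OC(=O)[C@]1(C)O[C@@H]1C | intermediate
23 | CNP0258430.3, (4Z,6S,7R,8S,10R)-6-{[(2R,3R)-2,3-dimethyloxirane-2-carbonyl]oxy}-1-oxo-3,10-epoxygermacra-2,4,11(13)-trien-12,8-olide | C=C1C(=O)O[C@H]2C[C@@]3(C)OC(=CC3=O)/C(C)=C\[C@H](OC(=O)[C@]3(C)O[C@@H]3C)[C@H]12 | target

Total step count: 16. Longest linear sequence: 12 steps (steps 1–3, 6–13 and 16).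

Steps most likely to fail

Step 8 (key step). The 6-exo closure through the ester tether may be slow because the reactive ester rotamer is disfavoured. 1,5-Hydrogen transfer from the allylic C6–H may compete. Facial selectivity at C7 may erode if the C6–OPMB group takes the position eclipsing the alkene. The acidic ring-fusion C–H of the product may be oxidised further. The fallback sets out from 10 and comes back at 15; it keeps the two-bond event but changes the tether to an ether so that closure is 5-exo and the product is not enolisable. Rh2(OAc)4-catalysed O–H insertion of 5-diazo-2,2-dimethyl-1,3-dioxane-4,6-dione into the primary hydroxyl of 10 would give the 5-alkoxy Meldrum's acid F1. Mn(OAc)3 with Cu(OAc)2 in AcOH would then close the C11 radical 5-exo on C7 (C6–OPMB and C8 trans on the new tetrahydrofuran) and lactonise C8 with loss of acetone, giving the quaternary tetrahydrofuran-fused lactone acid F2. SmI2 (THF–MeOH) would cleave the C11–O bond α to both carbonyls to the hydroxy lactone acid F3. Decarboxylative Mannich methylenation (aqueous CH2O, Et2NH; then NaOAc, AcOH, heat) would return to 15.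

Step 12. Ring closure may stall through slow catalyst loading at the hindered, oxygen-flanked C6 vinyl group, with oligomerisation and strain in forming the trisubstituted alkene taking over. The fallback sets out from 16 and comes back at 18 by relay ring-closing metathesis. Takai–Utimoto alkylidenation of 16 with 6,6-diiodohex-1-ene and CrCl2 (THF–DMF) would give the (E)-octa-2,7-dienyl relay substrate F4. The catalyst should then load at the unhindered terminal alkene, expel cyclopentene and be delivered intramolecularly to C5 for closure onto the isopropenyl group, giving 18.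

Step 9. The γ-lactone may open instead of the δ-lactone, the Mannich base may revert, or the C5 hydroxyl or the liberated amine may add back to the new methylene lactone. The fallback sets out from 12 and comes back at 15 by a stepwise methylenation of the parent lactone. Hydrolytic decarboxylation (H2O, DMSO, 100 °C) would give the γ-lactone alcohol F5, the γ-lactone being the thermodynamically preferred ring. Its dianion (LiN(i-Pr)2, THF, −78 °C) would be aminomethylated with Eschenmoser's salt to the amino lactone F6. N-Methylation (MeI) and NaHCO3-induced elimination of trimethylamine would give 15.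

Further compounds
F1 | step 8 | 5-({(2R,3E)-2-[(4-methoxybenzyl)oxy]-5-[(2R)-2-methyl-3-oxo-5-(prop-1-en-2-yl)-2,3-dihydrofuran-2-yl]pent-3-en-1-yl}oxy)-2,2-dimethyl-1,3-dioxane-4,6-dione | CC1(C)OC(=O)C(OC[C@H](OCc2ccc(OC)cc2)/C=C/C[C@@]2(C)OC(=CC2=O)C(C)=C)C(=O)O1
F2 | step 8 | cis-fused 3-[(4-methoxybenzyl)oxy]-4-{[(2R)-2-methyl-3-oxo-5-(prop-1-en-2-yl)-2,3-dihydrofuran-2-yl]methyl}-6-oxotetrahydrofuro[3,4-b]furan-6a-carboxylic acid, C6, C7 and C8 as in 15 | OC(=O)[C@]12OC[C@H](OCc3ccc(OC)cc3)[C@H]1[C@H](C[C@@]4(C)OC(=CC4=O)C(C)=C)OC2=O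
F3 | step 8 | (4R,5S)-4-{(1R)-2-hydroxy-1-[(4-methoxybenzyl)oxy]ethyl}-5-{[(2R)-2-methyl-3-oxo-5-(prop-1-en-2-yl)-2,3-dihydrofuran-2-yl]methyl}-2-oxooxolane-3-carboxylic acid (both configurations at C3) | OC[C@H](OCc1ccc(OC)cc1)[C@H]2[C@H](C[C@@]3(C)OC(=CC3=O)C(C)=C)OC(=O)C2C(O)=O
F4 | step 12 | (4R,5S)-4-{(1S,2E)-1-[(4-methoxybenzyl)oxy]octa-2,7-dien-1-yl}-3-methylidene-5-{[(2R)-2-methyl-3-oxo-5-(prop-1-en-2-yl)-2,3-dihydrofuran-2-yl]methyl}oxolan-2-one | C=C1C(=O)O[C@@H](C[C@@]2(C)OC(=CC2=O)C(C)=C)[C@@H]1[C@H](/C=C/CCCC=C)OCc1ccc(OC)cc1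
F5 | step 9 | (4R,5S)-4-{(1R)-2-hydroxy-1-[(4-methoxybenzyl)oxy]ethyl}-5-{[(2R)-2-methyl-3-oxo-5-(prop-1-en-2-yl)-2,3-dihydrofuran-2-yl]methyl}oxolan-2-one | C1C(=O)O[C@@H](C[C@@]2(C)OC(=CC2=O)C(C)=C)[C@@H]1[C@H](CO)OCc1ccc(OC)cc1
F6 | step 9 | 3-[(dimethylamino)methyl] derivative of F5 (both configurations at C3) | CN(C)CC1C(=O)O[C@@H](C[C@@]2(C)OC(=CC2=O)C(C)=C)[C@@H]1[C@H](CO)OCc1ccc(OC)cc1
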